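**Plan**

- Retrosynthesis: the three silyl ethers come off last. Ring C is cut at C4a–C4, C4–C3 and O1–C2, giving o-iodophenol 22, carbon monoxide 26 and aryl alkyne 25. In the side chain the C2'–C3' bond (enolate prenylation), the isopropenyl C=CH2 (from an acyl carbon) and the aryl–CH2CH2 bond (aryl cuprate plus β-lactone) are cut.
- Enabling feature: ring C (O1, C2, C3, C4) is joined to ring A only through C4a and C8a–O1. Ring A is a 2-alkyl-5-methoxyresorcinol whose two unsubstituted carbons (future C4a and C6) are equivalent, so one iodine next to a free hydroxyl fixes the 5-OMe/7-O/8-alkyl pattern. The pyranone then closes without oxidant or strong acid, which the isopropenyl group and tertiary alcohol would not tolerate.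
- Forward order: ring A (from 5-methoxyresorcinol) is C-alkylated, the chain is built, then the ring is iodinated, deprotected and monosilylated. Ring B enters as alkyne 25 from 2,4-dihydroxybenzaldehyde. Ring C is the only ring formed (step 14), followed by global desilylation.
- Stereochemistry: the single stereocentre (C2' of the hexyl chain, R) is set in step 4 by an (R)-4-benzyloxazolidinone-controlled prenylation. It is α to a carbonyl only up to ketone 17, which is methylenated without base.

Key step: step 14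

Remark: the stereocentre is read from the SMILES as (R) (isopropenyl > ArCH2 > CH2CH2 > H); compounds 1, 3, 7, 10, 23 and 26 and all reagents are taken as commercial.

**Route**

Step 1
Reactants: 1 5-methoxyresorcinol
Product: 2 1-methoxy-3,5-bis(methoxymethoxy)benzene
Conditions: MOMCl (2.5 equiv), i-Pr2NEt, CH2Cl2, 0 °C → rt
Reagents that add atoms: chloromethyl methyl ether, COCCl
Why: Double O-alkylation of the phenols (Williamson-type MOM ether formation) masks them as acetals that later direct ortho-lithiation.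

Step 2
Reactants: 2 1-methoxy-3,5-bis(methoxymethoxy)benzene; 3 β-propiolactone (oxetan-2-one)
Product: 6 3-[4-methoxy-2,6-bis(methoxymethoxy)phenyl]propanoic acid, via aryllithium 4 (not isolated), via lithium diarylcuprate 5 (not isolated)
Conditions: 2 (2.1 equiv), n-BuLi, THF, 0 °C; CuBr·SMe2 (1.05 equiv), −40 °C; 3 (1.0 equiv), −40 → 0 °C; aq. NH4Cl, then cold 1 M HCl to pH 4
Reagents that add atoms: none
Why: Directed ortho-metalation occurs at the one carbon flanked by two chelating MOM ethers, and the derived Gilman cuprate opens the strained β-lactone by SN2 attack at the CH2–O carbon (alkyl–oxygen cleavage) to give the arylpropanoic acid directly; one aryl group per copper is transferred and the other returns as 2.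

Step 3
Reactants: 6 3-[4-methoxy-2,6-bis(methoxymethoxy)phenyl]propanoic acid; 7 (R)-4-benzyl-1,3-oxazolidin-2-one
Product: 9 (4R)-4-benzyl-3-{3-[4-methoxy-2,6-bis(methoxymethoxy)phenyl]propanoyl}-1,3-oxazolidin-2-one, via mixed pivalic anhydride 8 (not isolated)
Conditions: PivCl, Et3N, THF, −20 °C; then 7, LiCl, −20 °C → rt
Reagents that add atoms: none
Why: N-acylation of the oxazolidinone through the mixed pivalic anhydride under LiCl/Et3N activation is the standard mild loading of an Evans auxiliary and leaves the MOM acetals untouched.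

Step 4
Reactants: 9 (4R)-4-benzyl-3-{3-[4-methoxy-2,6-bis(methoxymethoxy)phenyl]propanoyl}-1,3-oxazolidin-2-one; 10 prenyl bromide (1-bromo-3-methylbut-2-ene)
Product: 12 (4R)-4-benzyl-3-[(2R)-2-{[4-methoxy-2,6-bis(methoxymethoxy)phenyl]methyl}-5-methylhex-4-enoyl]-1,3-oxazolidin-2-one, via sodium Z-enolate 11 (not isolated)
Conditions: NaHMDS, THF, −78 °C; 10 (3 equiv), −78 → −40 °C
Reagents that add atoms: none
Why: Evans asymmetric alkylation: in the chelated sodium (Z)-enolate the C4 benzyl group of the (R)-auxiliary shields one face, so prenyl bromide enters from the other and should set the (2R) centre, the only stereocentre of the target; any minor diastereomer is removed by chromatography.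

Step 5
Reactants: 12 (4R)-4-benzyl-3-[(2R)-2-{[4-methoxy-2,6-bis(methoxymethoxy)phenyl]methyl}-5-methylhex-4-enoyl]-1,3-oxazolidin-2-one
Product: 13 (4R)-4-benzyl-3-[(2R)-5-hydroxy-2-{[4-methoxy-2,6-bis(methoxymethoxy)phenyl]methyl}-5-methylhexanoyl]-1,3-oxazolidin-2-one
Conditions: Co(acac)2 (20 mol %), PhSiH3, O2 (1 atm), THF, rt
Reagents that add atoms: dioxygen, O=O
Why: Mukaiyama hydration (metal-hydride hydrogen-atom transfer, O2 capture, silane reduction) places the hydroxyl at the more substituted carbon of the only alkene present, under neutral conditions that spare the imide, the MOM ethers and the α-stereocentre.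

Step 6
Reactants: 13 (4R)-4-benzyl-3-[(2R)-5-hydroxy-2-{[4-methoxy-2,6-bis(methoxymethoxy)phenyl]methyl}-5-methylhexanoyl]-1,3-oxazolidin-2-one
Product: 15 (2R)-5-hydroxy-2-{[4-methoxy-2,6-bis(methoxymethoxy)phenyl]methyl}-5-methylhexanoic acid, via lithium peroxycarboxylate 14 (not isolated)
Conditions: LiOH, 30 % H2O2, THF/H2O (3:1), 0 °C; aq. Na2SO3; cold 1 M HCl to pH 4; used directly
Reagents that add atoms: hydrogen peroxide (as LiOOH), OO
Why: Lithium hydroperoxide attacks the exocyclic imide carbonyl selectively (standard hydrolytic removal of an Evans auxiliary) without epimerisation, sulfite reduces the peracid salt to the acid, and the auxiliary is recovered.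

Step 7
Reactants: 15 (2R)-5-hydroxy-2-{[4-methoxy-2,6-bis(methoxymethoxy)phenyl]methyl}-5-methylhexanoic acid
Product: 17 (3R)-6-hydroxy-3-{[4-methoxy-2,6-bis(methoxymethoxy)phenyl]methyl}-6-methylheptan-2-one, via trilithium gem-diolate 16 (not isolated)
Conditions: MeLi (4 equiv), THF, −78 → 0 °C; inverse quench into cold aq. NH4Cl
Reagents that add atoms: methyllithium, [Li]C
Why: Addition of an organolithium to a lithium carboxylate stops at the gem-dialkoxide, which persists until the quench and so should give the methyl ketone and not the carbinol; two equivalents are consumed by the acid and hydroxyl protons, and the carboxylate is not enolised, so the stereocentre is retained.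

Step 8
Reactants: 17 (3R)-6-hydroxy-3-{[4-methoxy-2,6-bis(methoxymethoxy)phenyl]methyl}-6-methylheptan-2-one
Product: 18 (5R)-5-{[4-methoxy-2,6-bis(methoxymethoxy)phenyl]methyl}-2,6-dimethylhept-6-en-2-ol
Conditions: Cp2TiMe2 (3 equiv), toluene/THF, 65 °C, dark
Reagents that add atoms: dimethyltitanocene (Petasis reagent), C[Ti](C)(C1C=CC=C1)C1C=CC=C1
Why: Petasis olefination turns the methyl ketone into the isopropenyl group through a non-basic titanium methylidene, which avoids enolisation of the adjacent stereocentre (here epimerisation would mean racemisation) and tolerates acetals; the free hydroxyl only consumes reagent.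

Step 9
Reactants: 18 (5R)-5-{[4-methoxy-2,6-bis(methoxymethoxy)phenyl]methyl}-2,6-dimethylhept-6-en-2-ol
Product: 20 (5R)-5-{[3-iodo-4-methoxy-2,6-bis(methoxymethoxy)phenyl]methyl}-2,6-dimethylhept-6-en-2-ol, via dilithiated alkoxide 19 (not isolated)
Conditions: n-BuLi (2.3 equiv), THF, 0 °C; ICH2CH2I, −78 °C → rt
Reagents that add atoms: 1,2-diiodoethane, ICCI
Why: After deprotonation of the alcohol, directed ortho-metalation occurs at one of the two equivalent ring carbons flanked by OMOM and OMe, and 1,2-diiodoethane iodinates the aryllithium without free iodine that could trigger iodoetherification of the alkene.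

Step 10
Reactants: 20 (5R)-5-{[3-iodo-4-methoxy-2,6-bis(methoxymethoxy)phenyl]methyl}-2,6-dimethylhept-6-en-2-ol
Product: 21 2-[(2R)-5-hydroxy-5-methyl-2-(prop-1-en-2-yl)hexyl]-4-iodo-5-methoxybenzene-1,3-diol
Conditions: HCl (ca. 1 M) in MeOH, rt
Reagents that add atoms: none
Why: Acid-catalysed methanolysis of the two aryl MOM acetals proceeds under dilute acid at room temperature, conditions under which prenyl-type alkenes ortho to phenols, tertiary alcohols and aryl iodides are normally preserved.

Step 11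
Reactants: 21 2-[(2R)-5-hydroxy-5-methyl-2-(prop-1-en-2-yl)hexyl]-4-iodo-5-methoxybenzene-1,3-diol
Product: 22 2-[(2R)-5-hydroxy-5-methyl-2-(prop-1-en-2-yl)hexyl]-6-iodo-5-methoxy-3-[(triisopropylsilyl)oxy]phenol
Conditions: TIPSCl (1.1 equiv), imidazole, DMF, 0 °C → rt
Reagents that add atoms: chlorotriisopropylsilane, CC(C)[Si](Cl)(C(C)C)C(C)C
Why: Silylation with the bulky TIPSCl/imidazole pair is sterically governed and should occur at the hydroxyl that has a ring hydrogen as one neighbour, leaving free both the hydroxyl wedged between iodine and the branched alkyl group and the tertiary alcohol.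

Step 12
Reactants: 23 2,4-dihydroxybenzaldehyde
Product: 24 2,4-bis[(triisopropylsilyl)oxy]benzaldehyde
Conditions: TIPSOTf (2.3 equiv), 2,6-lutidine, CH2Cl2, 0 °C
Reagents that add atoms: triisopropylsilyl trifluoromethanesulfonate, CC(C)[Si](OS(=O)(=O)C(F)(F)F)(C(C)C)C(C)C
Why: The silyl triflate with 2,6-lutidine silylates both phenols, including the one hydrogen-bonded to the aldehyde; TIPS is chosen because it resists amine bases in the annulation yet is cleaved by fluoride.

Step 13
Reactants: 24 2,4-bis[(triisopropylsilyl)oxy]benzaldehyde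
Product: 25 1-ethynyl-2,4-bis[(triisopropylsilyl)oxy]benzene
Conditions: TMSCHN2, n-BuLi, THF, −78 °C; then 24, −78 °C → rt
Reagents that add atoms: (trimethylsilyl)diazomethane, C[Si](C)(C)C=[N+]=[N-]
Why: Colvin rearrangement (addition of lithiated TMS-diazomethane, Peterson-type elimination, loss of N2 and 1,2-hydride shift) converts the aryl aldehyde into the terminal alkyne without the carbonate/methanol medium that would cleave aryl silyl ethers.

Step 14
Reactants: 22 2-[(2R)-5-hydroxy-5-methyl-2-(prop-1-en-2-yl)hexyl]-6-iodo-5-methoxy-3-[(triisopropylsilyl)oxy]phenol; 25 1-ethynyl-2,4-bis[(triisopropylsilyl)oxy]benzene (1.3 equiv); 26 carbon monoxide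
Product: 29 5-methoxy-7-[(triisopropylsilyl)oxy]-2-{2,4-bis[(triisopropylsilyl)oxy]phenyl}-8-[(2R)-5-hydroxy-5-methyl-2-(prop-1-en-2-yl)hexyl]-4H-chromen-4-one, via ynone 27 (not isolated), via β-aminoenone 28 (not isolated)
Conditions: PdCl2(PPh3)2 (5 mol %), dppp (5 mol %), Et2NH, CO (5 bar), 60 °C, no copper
Reagents that add atoms: none
Why: Pd(0) inserts into the C–I bond (future C4a), CO insertion gives an aroyl-palladium, and amine-assisted alkynylation with reductive elimination gives ynone 27 (bonds C4a–C4 and C4–C3). Diethylamine adds to 27 to give β-aminoenone 28, and the C8a hydroxyl then displaces the amine in a 6-endo addition–elimination that forms O1–C2 and closes the pyranone ring. The closest known reaction is the palladium-catalysed carbonylative Sonogashira coupling of o-iodophenols with terminal alkynes with cyclisation to flavones in the same pot. No stereocentre is formed, and the existing one is remote from every reacting atom. Two selectivities are needed: CO uptake must outrun direct alkynylation (which would end in a 2-arylbenzofuran), secured by CO pressure, the absence of copper and the fast CO insertion of an electron-rich aryl-palladium; and 6-endo must outrun 5-exo closure (aurone), secured by the secondary-amine pathway through 28. Regiochemistry is fixed by the substrate, since iodine is ortho to the only free phenol and the 7-oxygen is silylated, and the non-oxidative, non-acidic medium should leave the isopropenyl group, tertiary alcohol and TIPS ethers intact.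

Step 15
Reactants: 29 5-methoxy-7-[(triisopropylsilyl)oxy]-2-{2,4-bis[(triisopropylsilyl)oxy]phenyl}-8-[(2R)-5-hydroxy-5-methyl-2-(prop-1-en-2-yl)hexyl]-4H-chromen-4-one
Product: 30 2-(2,4-dihydroxyphenyl)-7-hydroxy-8-[(2R)-5-hydroxy-5-methyl-2-(prop-1-en-2-yl)hexyl]-5-methoxy-4H-chromen-4-one (CNP0256984.1)
Conditions: TBAF (3.5 equiv), AcOH (3.5 equiv), THF, 0 °C → rt
Reagents that add atoms: none
Why: Fluoride-mediated desilylation cleaves the three aryl Si–O bonds rapidly, and the acetic acid buffer keeps the medium neither strongly basic nor acidic, so the isopropenyl group, tertiary alcohol and chromone are not exposed to harsh conditions.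

**Compound list**

1 | 5-methoxyresorcinol | COc1cc(O)cc(O)c1 | starting material
2 | 1-methoxy-3,5-bis(methoxymethoxy)benzene | COCOc1cc(OC)cc(OCOC)c1 | intermediate
3 | β-propiolactone (oxetan-2-one) | O=C1CCO1 | starting material
4 | [4-methoxy-2,6-bis(methoxymethoxy)phenyl]lithium (not isolated) | [Li]c1c(OCOC)cc(OC)cc1OCOC | intermediate
5 | lithium bis[4-methoxy-2,6-bis(methoxymethoxy)phenyl]cuprate (not isolated) | [Li+].COCOc1cc(OC)cc(OCOC)c1[Cu-]c1c(OCOC)cc(OC)cc1OCOC | intermediate
6 | 3-[4-methoxy-2,6-bis(methoxymethoxy)phenyl]propanoic acid | OC(=O)CCc1c(OCOC)cc(OC)cc1OCOC | intermediate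
7 | (R)-4-benzyl-1,3-oxazolidin-2-one | O=C1N[C@H](Cc2ccccc2)CO1 | starting material
8 | 3-[4-methoxy-2,6-bis(methoxymethoxy)phenyl]propanoic pivalic anhydride (not isolated) | CC(C)(C)C(=O)OC(=O)CCc1c(OCOC)cc(OC)cc1OCOC | intermediate
9 | (4R)-4-benzyl-3-{3-[4-methoxy-2,6-bis(methoxymethoxy)phenyl]propanoyl}-1,3-oxazolidin-2-one | O=C(CCc1c(OCOC)cc(OC)cc1OCOC)N1[C@H](Cc2ccccc2)COC1=O | intermediate
10 | prenyl bromide (1-bromo-3-methylbut-2-ene) | CC(C)=CCBr | starting material
11 | sodium (Z)-enolate of 9 (not isolated) | [Na+].[O-]/C(=C\Cc1c(OCOC)cc(OC)cc1OCOC)N1[C@H](Cc2ccccc2)COC1=O | intermediate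
12 | (4R)-4-benzyl-3-[(2R)-2-{[4-methoxy-2,6-bis(methoxymethoxy)phenyl]methyl}-5-methylhex-4-enoyl]-1,3-oxazolidin-2-one | O=C([C@H](CC=C(C)C)Cc1c(OCOC)cc(OC)cc1OCOC)N1[C@H](Cc2ccccc2)COC1=O | intermediate
13 | (4R)-4-benzyl-3-[(2R)-5-hydroxy-2-{[4-methoxy-2,6-bis(methoxymethoxy)phenyl]methyl}-5-methylhexanoyl]-1,3-oxazolidin-2-one | O=C([C@H](CCC(C)(C)O)Cc1c(OCOC)cc(OC)cc1OCOC)N1[C@H](Cc2ccccc2)COC1=O | intermediate
14 | lithium (2R)-5-hydroxy-2-{[4-methoxy-2,6-bis(methoxymethoxy)phenyl]methyl}-5-methylhexaneperoxoate (not isolated) | [Li+].[O-]OC(=O)[C@H](CCC(C)(C)O)Cc1c(OCOC)cc(OC)cc1OCOC | intermediate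
15 | (2R)-5-hydroxy-2-{[4-methoxy-2,6-bis(methoxymethoxy)phenyl]methyl}-5-methylhexanoic acid | OC(=O)[C@H](CCC(C)(C)O)Cc1c(OCOC)cc(OC)cc1OCOC | intermediate
16 | trilithium gem-diolate/alkoxide from 15 and MeLi (not isolated) | [Li+].[Li+].[Li+].CC([O-])([O-])[C@H](CCC(C)(C)[O-])Cc1c(OCOC)cc(OC)cc1OCOC | intermediate
17 | (3R)-6-hydroxy-3-{[4-methoxy-2,6-bis(methoxymethoxy)phenyl]methyl}-6-methylheptan-2-one | CC(=O)[C@H](CCC(C)(C)O)Cc1c(OCOC)cc(OC)cc1OCOC | intermediate
18 | (5R)-5-{[4-methoxy-2,6-bis(methoxymethoxy)phenyl]methyl}-2,6-dimethylhept-6-en-2-ol | C=C(C)[C@H](CCC(C)(C)O)Cc1c(OCOC)cc(OC)cc1OCOC | intermediate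
19 | ring-lithiated lithium alkoxide of 18 (not isolated) | [Li+].C=C(C)[C@H](CCC(C)(C)[O-])Cc1c(OCOC)cc(OC)c([Li])c1OCOC | intermediate
20 | (5R)-5-{[3-iodo-4-methoxy-2,6-bis(methoxymethoxy)phenyl]methyl}-2,6-dimethylhept-6-en-2-ol | C=C(C)[C@H](CCC(C)(C)O)Cc1c(OCOC)cc(OC)c(I)c1OCOC | intermediate
21 | 2-[(2R)-5-hydroxy-5-methyl-2-(prop-1-en-2-yl)hexyl]-4-iodo-5-methoxybenzene-1,3-diol | C=C(C)[C@H](CCC(C)(C)O)Cc1c(O)cc(OC)c(I)c1O | intermediate
22 | 2-[(2R)-5-hydroxy-5-methyl-2-(prop-1-en-2-yl)hexyl]-6-iodo-5-methoxy-3-[(triisopropylsilyl)oxy]phenol | C=C(C)[C@H](CCC(C)(C)O)Cc1c(O[Si](C(C)C)(C(C)C)C(C)C)cc(OC)c(I)c1O | intermediate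
23 | 2,4-dihydroxybenzaldehyde | O=Cc1ccc(O)cc1O | starting material
24 | 2,4-bis[(triisopropylsilyl)oxy]benzaldehyde | O=Cc1ccc(O[Si](C(C)C)(C(C)C)C(C)C)cc1O[Si](C(C)C)(C(C)C)C(C)C | intermediate
25 | 1-ethynyl-2,4-bis[(triisopropylsilyl)oxy]benzene | C#Cc1ccc(O[Si](C(C)C)(C(C)C)C(C)C)cc1O[Si](C(C)C)(C(C)C)C(C)C | intermediate
26 | carbon monoxide | [C-]#[O+] | starting material
27 | 1-{2-hydroxy-3-[(2R)-5-hydroxy-5-methyl-2-(prop-1-en-2-yl)hexyl]-6-methoxy-4-[(triisopropylsilyl)oxy]phenyl}-3-{2,4-bis[(triisopropylsilyl)oxy]phenyl}prop-2-yn-1-one (not isolated) | C=C(C)[C@H](CCC(C)(C)O)Cc1c(O[Si](C(C)C)(C(C)C)C(C)C)cc(OC)c(C(=O)C#Cc2ccc(O[Si](C(C)C)(C(C)C)C(C)C)cc2O[Si](C(C)C)(C(C)C)C(C)C)c1O | intermediate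
28 | 3-(diethylamino)-1-{2-hydroxy-3-[(2R)-5-hydroxy-5-methyl-2-(prop-1-en-2-yl)hexyl]-6-methoxy-4-[(triisopropylsilyl)oxy]phenyl}-3-{2,4-bis[(triisopropylsilyl)oxy]phenyl}prop-2-en-1-one (not isolated) | C=C(C)[C@H](CCC(C)(C)O)Cc1c(O[Si](C(C)C)(C(C)C)C(C)C)cc(OC)c(C(=O)C=C(N(CC)CC)c2ccc(O[Si](C(C)C)(C(C)C)C(C)C)cc2O[Si](C(C)C)(C(C)C)C(C)C)c1O | intermediate
29 | 5-methoxy-7-[(triisopropylsilyl)oxy]-2-{2,4-bis[(triisopropylsilyl)oxy]phenyl}-8-[(2R)-5-hydroxy-5-methyl-2-(prop-1-en-2-yl)hexyl]-4H-chromen-4-one | C=C(C)[C@H](CCC(C)(C)O)Cc1c(O[Si](C(C)C)(C(C)C)C(C)C)cc(OC)c2c(=O)cc(-c3ccc(O[Si](C(C)C)(C(C)C)C(C)C)cc3O[Si](C(C)C)(C(C)C)C(C)C)oc12 | intermediate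
30 | 2-(2,4-dihydroxyphenyl)-7-hydroxy-8-[(2R)-5-hydroxy-5-methyl-2-(prop-1-en-2-yl)hexyl]-5-methoxy-4H-chromen-4-one | C=C(C)[C@H](CCC(C)(C)O)Cc1c(O)cc(OC)c2c(=O)cc(-c3ccc(O)cc3O)oc12 | target

**Step count**

Total: 15 steps. Longest linear sequence: 13 steps (steps 1–11, 14, 15); the alkyne branch (steps 12–13) has two steps.

**Steps most likely to fail**

Step 14 (key step). The aryl-palladium may be alkynylated before it takes up CO, and the resulting o-alkynylphenol would then close 5-endo to a benzofuran. The aroyl-palladium may be captured by diethylamine as an amide, closure may go 5-exo, or oxidative addition at the doubly ortho-substituted, electron-rich C–I bond may be slow. The fallback builds the same ynone without palladium or CO and sets out from 22 and 25. Alkyne 25 is converted (n-BuLi, THF, −78 °C; then N-methoxy-N-methylcarbamoyl chloride) into the Weinreb ynamide N-methoxy-N-methyl-3-{2,4-bis[(triisopropylsilyl)oxy]phenyl}prop-2-ynamide F1. Iodophenol 22 is deprotonated at both hydroxyls with MeLi and subjected to iodine–lithium exchange with t-BuLi at −78 °C, giving the trilithiated aryl species F2. Addition of F2 to F1 (Weinreb ketone synthesis) should give ynone 27 after work-up, now as an isolated compound. Diethylamine in ethanol at room temperature then closes 27 through 28 to 29, where the route is rejoined.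

Step 2. Attack of the doubly ortho-substituted aryl group on the lactone CH2–O carbon may be slow, so that acyl–oxygen attack or oligomerisation of the lactone takes over; in addition only half of the aryl groups can be transferred. The fallback sets out from 2 and uses the same aryllithium 4. Quenching 4 with DMF should give 4-methoxy-2,6-bis(methoxymethoxy)benzaldehyde F3. Knoevenagel–Doebner condensation of F3 with malonic acid (pyridine, cat. piperidine, 90 °C) should give (E)-3-[4-methoxy-2,6-bis(methoxymethoxy)phenyl]prop-2-enoic acid F4. Hydrogenation of F4 (H2, Pd/C, EtOAc) returns to the route at acid 6.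

Step 11. Discrimination between the two phenols may be insufficient, leading to silylation at the iodine-flanked hydroxyl or at both. The fallback removes the need for site selection and sets out from 21. Both phenols are acetylated (Ac2O, pyridine, no DMAP, so the tertiary alcohol stays free) to give 2-[(2R)-5-hydroxy-5-methyl-2-(prop-1-en-2-yl)hexyl]-4-iodo-5-methoxy-1,3-phenylene diacetate F5. F5 is submitted with 25 and 26 to the conditions of step 14; diethylamine cleaves both aryl acetates in the flask, so the annulation should give 7-hydroxy-5-methoxy-2-{2,4-bis[(triisopropylsilyl)oxy]phenyl}-8-[(2R)-5-hydroxy-5-methyl-2-(prop-1-en-2-yl)hexyl]-4H-chromen-4-one F6. Desilylation of F6 as in step 15 rejoins the route at target 30.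

**Further compounds**

F1 | step 14 | N-methoxy-N-methyl-3-{2,4-bis[(triisopropylsilyl)oxy]phenyl}prop-2-ynamide | CON(C)C(=O)C#Cc1ccc(O[Si](C(C)C)(C(C)C)C(C)C)cc1O[Si](C(C)C)(C(C)C)C(C)C
F2 | step 14 | trilithiated aryl species from 22 (lithium phenoxide, lithium alkoxide, aryllithium) | [Li+].[Li+].C=C(C)[C@H](CCC(C)(C)[O-])Cc1c(O[Si](C(C)C)(C(C)C)C(C)C)cc(OC)c([Li])c1[O-]
F3 | step 2 | 4-methoxy-2,6-bis(methoxymethoxy)benzaldehyde | O=Cc1c(OCOC)cc(OC)cc1OCOC
F4 | step 2 | (E)-3-[4-methoxy-2,6-bis(methoxymethoxy)phenyl]prop-2-enoic acid | OC(=O)/C=C/c1c(OCOC)cc(OC)cc1OCOC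
F5 | step 11 | 2-[(2R)-5-hydroxy-5-methyl-2-(prop-1-en-2-yl)hexyl]-4-iodo-5-methoxy-1,3-phenylene diacetate | C=C(C)[C@H](CCC(C)(C)O)Cc1c(OC(C)=O)cc(OC)c(I)c1OC(C)=O
F6 | step 11 | 7-hydroxy-5-methoxy-2-{2,4-bis[(triisopropylsilyl)oxy]phenyl}-8-[(2R)-5-hydroxy-5-methyl-2-(prop-1-en-2-yl)hexyl]-4H-chromen-4-one | C=C(C)[C@H](CCC(C)(C)O)Cc1c(O)cc(OC)c2c(=O)cc(-c3ccc(O[Si](C(C)C)(C(C)C)C(C)C)cc3O[Si](C(C)C)(C(C)C)C(C)C)oc12
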